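**Plan**

1. Retrosynthesis: the palmitoleate C–O bond is cut first; the polyene is then cut at C11=C12 and C11'=C12' (two Wittig bonds) into a C10 dialdehyde and two C15 phosphonium salts; the hydroxylated C15 salt is cut at C6–C7 into a ring A enol triflate and a C6 dienylstannane.
2. Forward: no ring is built; ring A arrives intact from ketoisophorone and ring B from β-ionone; the chain is joined ring B C15 + C10 → C25 aldehyde, then + ring A C15 → C40, and O-acylation is last.
3. Enabling feature: ring A (C1–C6) holds the only stereocentre, C3, and its pattern (gem-dimethyl C1, oxygen on C3, methyl on C5, chain on C6) is that of achiral ketoisophorone; C5 ends as an sp2 atom of the C5=C6 ring alkene, so it can serve as a transient stereocentre.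
4. Stereochemistry: (3R) comes from a two-enzyme reduction of ketoisophorone (alkene first, then the C3 carbonyl); C5 is flattened at enol triflate formation; 7E from syn-hydrostannylation and stereoretentive Stille coupling, 9E/9'E from the C6 enynol, the vinyl-ionol route and salt crystallisation, 11E/11'E from Wittig olefination plus thermal equilibration; the Z alkene is bought with palmitoleic acid.

Key step: step 1

Assumption: both reductases are used as heterologously expressed catalysts and are not counted as starting materials; β-ionone is added as a fifth commercial starting material to supply ring B. Ring atoms of the cyclohexane intermediates carry cyclohexanone numbering (C4 and C6 of 3 are carotenoid C3 and C5).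

**Step 1**
Reactants: 1 ketoisophorone (2,6,6-trimethylcyclohex-2-ene-1,4-dione)
Product: 3 (4R,6R)-4-hydroxy-2,2,6-trimethylcyclohexan-1-one (actinol), via (6R)-levodione 2 (not isolated)
Conditions: old yellow enzyme 2 (ene-reductase of S. cerevisiae), NADP+ (cat.), glucose dehydrogenase, D-glucose, 0.2 M K2HPO4/KH2PO4 buffer pH 6.8, 30 °C until 1 is consumed; then levodione reductase (C. aquaticum), NAD+ (cat.), 30 °C; EtOAc extraction, crystallisation
Reagents that add atoms: none
Why: The flavin of the ene-reductase, reduced by NADPH, passes hydride to the β-carbon of the bound enone while an active-site tyrosine protonates the α-carbon from the opposite face, so H2 is added anti across C2=C3 of 1 and the methyl-bearing carbon becomes the (6R) centre of 2. Levodione reductase, a short-chain dehydrogenase, then transfers hydride from NADH to one face of the C4 carbonyl of 2 and should give the (4R) carbinol trans to the C6 methyl group, glucose dehydrogenase recycling both cofactors at the expense of glucose. The closest known reaction type is the ene-reductase/carbonyl-reductase cascade on cyclic enones and enediones, and no ring is closed. Both new stereocentres are under catalyst control, and the second is matched by the substrate, because the axial C2 methyl group blocks axial hydride approach to C4 and equatorial delivery leads to the same trans alcohol. The step needs enantioface selection at the alkene, C4-over-C1 carbonyl selection and alkene-before-carbonyl ordering: the C1 carbonyl is buried between quaternary C2 and C6, the carbonyl reductase is added only after 1 has gone so that it cannot reduce 1 to 4-hydroxyisophorone, and the slightly acidic buffer slows enolisation of 2 at C6. The expected preference of the reductase for (6R)-2 should keep any (6S) ketone from being carried into the C4 centre.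

**Step 2**
Reactants: 3 (4R,6R)-actinol
Product: 4 (4R,6R)-2,2,6-trimethyl-4-(triethylsilyloxy)cyclohexan-1-one
Conditions: Et3SiCl, imidazole, DMF, 0 °C → rt
Reagents that add atoms: chlorotriethylsilane, CC[Si](Cl)(CC)CC
Why: Imidazole-promoted silylation of a secondary alcohol (silyl ether formation) touches neither stereocentre, and the triethylsilyl ether tolerates amide base and palladium catalysis yet is removed by mild acid methanolysis in step 6.

**Step 3**
Reactants: 4 triethylsilyl ether of actinol
Product: 6 (4R)-2,6,6-trimethyl-4-(triethylsilyloxy)cyclohex-1-en-1-yl trifluoromethanesulfonate, via lithium enolate 5 (not isolated)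
Conditions: LiN(iPr)2, THF, −78 → 0 °C; PhNTf2, 0 °C → rt; aq. work-up
Reagents that add atoms: N-phenylbis(trifluoromethanesulfonimide), O=S(=O)(N(c1ccccc1)S(=O)(=O)C(F)(F)F)C(F)(F)F
Why: Deprotonation is possible only at C6–H because C2 is quaternary, so enolate O-triflation (enol triflate formation) should give one regioisomer in which the transient centre is flattened into the future C5=C6 ring alkene, while the γ-silyloxy group cannot be lost by β-elimination and C4 is untouched.

**Step 4**
Reactants: 7 (E)-3-methylpent-2-en-4-yn-1-ol
Product: 8 (2E,4E)-3-methyl-5-(tributylstannyl)penta-2,4-dien-1-ol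
Conditions: Bu3SnH (slow addition), PdCl2(PPh3)2 (2 mol %), THF, 0 °C → rt
Reagents that add atoms: tributyltin hydride, CCCC[SnH](CCCC)CCCC
Why: Palladium-catalysed hydrostannylation adds Sn–H syn across the terminal alkyne with tin at the unhindered terminus (the 3-methyl group shields the internal carbon), which should give the (E)-vinylstannane and leave the existing 2E alkene and the free alcohol untouched.

**Step 5**
Reactants: 6 ring A enol triflate; 8 dienylstannane
Product: 9 (2E,4E)-3-methyl-5-[(4R)-2,6,6-trimethyl-4-(triethylsilyloxy)cyclohex-1-en-1-yl]penta-2,4-dien-1-ol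
Conditions: Pd2(dba)3 (2.5 mol %), AsPh3 (20 mol %), NMP, 60 °C, argon, dark
Reagents that add atoms: none
Why: Stille cross-coupling (insertion of zerovalent palladium into the C–OTf bond, alkenyl transfer from tin, reductive elimination) retains both alkene geometries, and the easily dissociating AsPh3 ligand in polar NMP is chosen to speed the transmetalation that the doubly flanked tetrasubstituted triflate slows, the free allylic alcohol and the silyl ether being inert.

**Step 6**
Reactants: 9 silyl-protected C15 dienol
Product: 11 [(2E,4E)-5-[(4R)-4-hydroxy-2,6,6-trimethylcyclohex-1-en-1-yl]-3-methylpenta-2,4-dien-1-yl]triphenylphosphonium bromide, via C15 diol 10 (not isolated)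
Conditions: PPh3·HBr (1.2 equiv), MeOH, 0 °C → rt, dark; crystallisation
Reagents that add atoms: triphenylphosphine hydrobromide, [Br-].[PH+](c1ccccc1)(c1ccccc1)c1ccccc1
Why: Acid methanolysis of the triethylsilyl ether should be faster than ionisation of the primary dienylic alcohol, whose delocalised cation is then trapped by PPh3 at the unhindered terminus (SN1-type phosphonium salt formation from an allylic alcohol); the homoallylic C3 carbinol cannot ionise and keeps its configuration, and crystallisation removes any 2Z salt formed through the cation.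

**Step 7**
Reactants: 12 β-ionone
Product: 13 vinyl-β-ionol, racemic (1E)-3-methyl-1-(2,6,6-trimethylcyclohex-1-en-1-yl)penta-1,4-dien-3-ol
Conditions: CH2=CHMgBr, THF, 0 °C; then H2O
Reagents that add atoms: vinylmagnesium bromide, C=C[Mg]Br
Why: Grignard 1,2-addition to the ketone carbonyl is favoured over conjugate addition because the β-carbon carries the bulky trimethylcyclohexenyl group, and the new carbinol centre is lost in the next step, so its configuration is irrelevant.

**Step 8**
Reactants: 13 vinyl-β-ionol
Product: 14 [(2E,4E)-3-methyl-5-(2,6,6-trimethylcyclohex-1-en-1-yl)penta-2,4-dien-1-yl]triphenylphosphonium bromide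
Conditions: PPh3·HBr, MeOH, rt; crystallisation (EtOAc)
Reagents that add atoms: triphenylphosphine hydrobromide, [Br-].[PH+](c1ccccc1)(c1ccccc1)c1ccccc1
Why: Ionisation of the tertiary bis-allylic alcohol and capture of the pentadienyl cation by PPh3 at the primary terminus (SN1' allylic transposition, the standard C15 Wittig salt synthesis) should give the conjugated salt, and crystallisation secures the (2E,4E) isomer.

**Step 9**
Reactants: 14 ring B C15 phosphonium bromide; 15 (2E,4E,6E)-2,7-dimethylocta-2,4,6-trienedial
Product: 17 all-E β-apo-12'-carotenal (C25 aldehyde), via C15 ylide 16 (not isolated)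
Conditions: 15 (3 equiv), NaOMe (1.0 equiv, slow addition), MeOH/CH2Cl2, 0 °C → rt, argon, dark; then n-heptane, reflux; chromatography (15 recovered)
Reagents that add atoms: none
Why: Wittig olefination of the semistabilised allylic ylide with an excess of the symmetrical dialdehyde favours mono-olefination, since the remaining formyl group of the longer polyenal 17 is less electrophilic than those of 15, and heating equilibrates the hindered 11Z isomer to the all-E aldehyde.

**Step 10**
Reactants: 11 ring A hydroxy C15 phosphonium bromide; 17 β-apo-12'-carotenal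
Product: 19 (3R)-β-cryptoxanthin (all-E), via hydroxy C15 ylide 18 (not isolated)
Conditions: NaOMe (1.1 equiv), MeOH/CH2Cl2, 0 °C → rt, argon, dark; then EtOH, reflux (Z → E); crystallisation
Reagents that add atoms: none
Why: Wittig olefination forms C11=C12 and completes the C40 chain; the free secondary hydroxyl is tolerated because alkoxide formation in methanol is reversible, C3 is not involved, and thermal equilibration with crystallisation should deliver the all-E isomer.

**Step 11**
Reactants: 19 (3R)-β-cryptoxanthin; 20 palmitoleic acid, (9Z)-hexadec-9-enoic acid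
Product: 21 (3R)-β-cryptoxanthin palmitoleate, CNP0382087.1
Conditions: DCC, DMAP (cat.), CH2Cl2, rt, argon, dark
Reagents that add atoms: none
Why: Steglich esterification (carbodiimide activation, DMAP-catalysed acyl transfer) acylates the single hydroxyl at oxygen under neutral conditions at room temperature, so the C3–O bond and configuration, the all-E polyene and the Z alkene of the acyl chain are left unchanged.

**Compound list**

1 | ketoisophorone, 2,6,6-trimethylcyclohex-2-ene-1,4-dione | CC1=CC(=O)CC(C)(C)C1=O | starting material
2 | (6R)-levodione, (6R)-2,2,6-trimethylcyclohexane-1,4-dione | C[C@@H]1CC(=O)CC(C)(C)C1=O | intermediate (not isolated)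
3 | (4R,6R)-4-hydroxy-2,2,6-trimethylcyclohexan-1-one (actinol) | O[C@@H]1C[C@@H](C)C(=O)C(C)(C)C1 | intermediate
4 | (4R,6R)-2,2,6-trimethyl-4-(triethylsilyloxy)cyclohexan-1-one | CC[Si](CC)(CC)O[C@@H]1C[C@@H](C)C(=O)C(C)(C)C1 | intermediate
5 | lithium (4R)-2,6,6-trimethyl-4-(triethylsilyloxy)cyclohex-1-en-1-olate | CC[Si](CC)(CC)O[C@@H]1CC(C)=C(O[Li])C(C)(C)C1 | intermediate (not isolated)
6 | (4R)-2,6,6-trimethyl-4-(triethylsilyloxy)cyclohex-1-en-1-yl trifluoromethanesulfonate | CC[Si](CC)(CC)O[C@@H]1CC(C)=C(OS(=O)(=O)C(F)(F)F)C(C)(C)C1 | intermediate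
7 | (E)-3-methylpent-2-en-4-yn-1-ol | C#C/C(C)=C/CO | starting material
8 | (2E,4E)-3-methyl-5-(tributylstannyl)penta-2,4-dien-1-ol | CCCC[Sn](CCCC)(CCCC)/C=C/C(C)=C/CO | intermediate
9 | (2E,4E)-3-methyl-5-[(4R)-2,6,6-trimethyl-4-(triethylsilyloxy)cyclohex-1-en-1-yl]penta-2,4-dien-1-ol | CC[Si](CC)(CC)O[C@@H]1CC(C)=C(/C=C/C(C)=C/CO)C(C)(C)C1 | intermediate
10 | (1R)-4-[(1E,3E)-5-hydroxy-3-methylpenta-1,3-dien-1-yl]-3,5,5-trimethylcyclohex-3-en-1-ol | O[C@@H]1CC(C)=C(/C=C/C(C)=C/CO)C(C)(C)C1 | intermediate (not isolated)
11 | [(2E,4E)-5-[(4R)-4-hydroxy-2,6,6-trimethylcyclohex-1-en-1-yl]-3-methylpenta-2,4-dien-1-yl]triphenylphosphonium bromide | O[C@@H]1CC(C)=C(/C=C/C(C)=C/C[P+](c2ccccc2)(c2ccccc2)c2ccccc2)C(C)(C)C1.[Br-] | intermediate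
12 | β-ionone, (E)-4-(2,6,6-trimethylcyclohex-1-en-1-yl)but-3-en-2-one | CC(=O)/C=C/C1=C(C)CCCC1(C)C | starting material
13 | vinyl-β-ionol, racemic (1E)-3-methyl-1-(2,6,6-trimethylcyclohex-1-en-1-yl)penta-1,4-dien-3-ol | CC1=C(/C=C/C(C)(O)C=C)C(C)(C)CCC1 | intermediate
14 | [(2E,4E)-3-methyl-5-(2,6,6-trimethylcyclohex-1-en-1-yl)penta-2,4-dien-1-yl]triphenylphosphonium bromide | CC1=C(/C=C/C(C)=C/C[P+](c2ccccc2)(c2ccccc2)c2ccccc2)C(C)(C)CCC1.[Br-] | intermediate
15 | (2E,4E,6E)-2,7-dimethylocta-2,4,6-trienedial (C10 dialdehyde) | O=C/C(C)=C/C=C/C=C(C)/C=O | starting material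
16 | ylide of 14, [(2E,4E)-3-methyl-5-(2,6,6-trimethylcyclohex-1-en-1-yl)penta-2,4-dien-1-ylidene]triphenylphosphorane | CC1=C(/C=C/C(C)=C/C=P(c2ccccc2)(c2ccccc2)c2ccccc2)C(C)(C)CCC1 | intermediate (not isolated)
17 | all-E β-apo-12'-carotenal (C25 aldehyde) | CC1=C(/C=C/C(C)=C/C=C/C(C)=C/C=C/C=C(C)/C=O)C(C)(C)CCC1 | intermediate
18 | ylide of 11, [(2E,4E)-5-[(4R)-4-hydroxy-2,6,6-trimethylcyclohex-1-en-1-yl]-3-methylpenta-2,4-dien-1-ylidene]triphenylphosphorane | O[C@@H]1CC(C)=C(/C=C/C(C)=C/C=P(c2ccccc2)(c2ccccc2)c2ccccc2)C(C)(C)C1 | intermediate (not isolated)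
19 | (3R)-β-cryptoxanthin, all-E | O[C@@H]1CC(C)=C(/C=C/C(C)=C/C=C/C(C)=C/C=C/C=C(C)/C=C/C=C(C)/C=C/C2=C(C)CCCC2(C)C)C(C)(C)C1 | intermediate
20 | palmitoleic acid, (9Z)-hexadec-9-enoic acid | CCCCCC/C=C\CCCCCCCC(=O)O | starting material
21 | (3R)-β-cryptoxanthin palmitoleate, CNP0382087.1 | CCCCCC/C=C\CCCCCCCC(=O)O[C@@H]1CC(C)=C(/C=C/C(C)=C/C=C/C(C)=C/C=C/C=C(C)/C=C/C=C(C)/C=C/C2=C(C)CCCC2(C)C)C(C)(C)C1 | target

**Step count**

Total: 11 steps. Longest linear sequence: 7 steps (1, 2, 3, 5, 6, 10, 11) from ketoisophorone.

**Steps most likely to fail**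

Step 5. Transmetalation at the tetrasubstituted alkenylpalladium, flanked by a gem-dimethyl carbon and a methyl-bearing carbon, may be so slow that protodestannylation and stannane homocoupling consume the diene partner and prolonged heating erodes the diene geometry. The fallback sets out from triflate 6 and enynol 7 and changes the union to an sp–sp2 coupling. Sonogashira coupling (Pd(PPh3)4, CuI, iPr2NH, DMF, rt), in which the slim copper acetylide is far less sensitive to the flanking groups, should give (2E)-3-methyl-5-[(4R)-2,6,6-trimethyl-4-(triethylsilyloxy)cyclohex-1-en-1-yl]pent-2-en-4-yn-1-ol F1. Z-selective semi-reduction of the conjugated triple bond with Zn dust activated by Cu(OAc)2 and AgNO3 in MeOH/H2O should give (2E,4Z)-3-methyl-5-[(4R)-2,6,6-trimethyl-4-(triethylsilyloxy)cyclohex-1-en-1-yl]penta-2,4-dien-1-ol F2. The strongly congested 4Z alkene is then equilibrated to 4E with catalytic I2 in hexane under room light, and the route is rejoined at compound 9.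

Step 9. The ylide may not discriminate enough between dialdehyde 15 and the product aldehyde 17, so that double olefination to the symmetrical C40 hydrocarbon consumes the salt and the mixture becomes hard to separate. The fallback sets out from 15 and desymmetrises it before the olefination. Statistical mono-acetalisation with 2,2-dimethylpropane-1,3-diol (1 equiv, cat. pyridinium p-toluenesulfonate, toluene, 4 Å molecular sieves; dialdehyde and bis-acetal recycled) should give (2E,4E,6E)-7-(5,5-dimethyl-1,3-dioxan-2-yl)-2-methylocta-2,4,6-trienal F3. Wittig reaction of F3 with salt 14 (NaOMe, MeOH/CH2Cl2) should give the C25 acetal, β-apo-12'-carotenal 2,2-dimethylpropane-1,3-diyl acetal F4. Hydrolysis with dilute aqueous oxalic acid in THF, followed by thermal equilibration in heptane, returns to compound 17.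

Step 1. Carbonyl reduction may compete before the alkene reduction is complete, enolisation of 2 at C6 in the buffer may erode its enantiopurity, or the second enzyme may turn over too slowly for full conversion. The fallback sets out from 2, which is extracted after the ene-reductase stage, and replaces enzyme control at C4 by substrate control. Reduction with LiBH(s-Bu)3 in THF at −78 °C should attack only the unhindered C4 carbonyl, from the equatorial direction because the axial C2 methyl group blocks the axial path, and so give the axial alcohol trans to the C6 methyl group; crystallisation removes any cis diastereomer. The route is rejoined at compound 3, and no new compound is made (F0).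

**Further compounds**

F1 | step 5 | (2E)-3-methyl-5-[(4R)-2,6,6-trimethyl-4-(triethylsilyloxy)cyclohex-1-en-1-yl]pent-2-en-4-yn-1-ol | CC[Si](CC)(CC)O[C@@H]1CC(C)=C(C#C/C(C)=C/CO)C(C)(C)C1
F2 | step 5 | (2E,4Z)-3-methyl-5-[(4R)-2,6,6-trimethyl-4-(triethylsilyloxy)cyclohex-1-en-1-yl]penta-2,4-dien-1-ol | CC[Si](CC)(CC)O[C@@H]1CC(C)=C(/C=C\C(C)=C\CO)C(C)(C)C1
F3 | step 9 | (2E,4E,6E)-7-(5,5-dimethyl-1,3-dioxan-2-yl)-2-methylocta-2,4,6-trienal | O=C/C(C)=C/C=C/C=C(C)/C1OCC(C)(C)CO1
F4 | step 9 | β-apo-12'-carotenal 2,2-dimethylpropane-1,3-diyl acetal | CC1=C(/C=C/C(C)=C/C=C/C(C)=C/C=C/C=C(C)/C2OCC(C)(C)CO2)C(C)(C)CCC1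
F0 | step 1 | none | none
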